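**Strategy**

Labdane numbering is used. Ring B (C5 to C10, with CH3-17 on C8) comes intact from (S)-carvone, whose isopropenyl group already holds C4, C18 and C19; the whole plan rests on closing ring A onto it through the C3–C4 bond. The precursor is the carvone carrying CH3-20 and an acryloyl group (C1–C3) on C10, with the isopropenyl group epoxidised as both C4 epimers. Trivalent titanium opens the epoxide to a planar tertiary C4 radical that adds 6-endo to the vinyl ketone, giving ring A, the quaternary C4 and the free equatorial C18 hydroxymethyl in one operation. The feature exploited is the oxygenated quaternary C4 (CH3-19, CH2OH-18) next to C5 of ring B.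

Key step: step 5

Remark: epimer mixtures at centres that a later step destroys (C10 in 3, the carbinol carbon in 6, C4 in 8, C9 in 18) are carried on without separation.

**Route**

Step 1
Reactants: 1 (S)-carvone
Product: 3 6-methylcarvone (C10 epimers), via carvone lithium enolate 2 (not isolated)
Conditions: LiN(i-Pr)2 (LDA), THF, −78 °C; MeI, −78 to −20 °C
Reagents that add atoms: iodomethane, CI
Why: Kinetic deprotonation of the cross-conjugated enone occurs at the alpha-prime methylene (C10) and the lithium enolate is C-methylated (enolate alkylation), the new C10 centre being formed as an epimer mixture that is irrelevant because step 2 makes it trigonal again.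

Step 2
Reactants: 3 6-methylcarvone; 4 acrolein
Product: 6 aldol adduct with CH3-20 cis to the isopropenyl group (carbinol epimers), via lithium enolate of 6-methylcarvone 5 (not isolated)
Conditions: LiN(i-Pr)2 (LDA), THF, −78 °C; 4, −78 °C; AcOH quench at −78 °C
Reagents that add atoms: none
Why: A second kinetic enolisation at the tertiary C10 gives a tetrasubstituted lithium enolate that adds 1,2 to acrolein (lithium aldol addition) on the face anti to the vicinal isopropenyl group on C5, which fixes the quaternary C10, while the unselectively formed carbinol centre is removed in step 3.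

Step 3
Reactants: 6 aldol adduct
Product: 7 vinyl ketone (C10 acryloyl, isopropenyl on C5)
Conditions: Dess–Martin periodinane, CH2Cl2, 0 °C to rt
Reagents that add atoms: none
Why: Dess–Martin oxidation converts the secondary allylic alcohol to the enone under non-basic conditions, so retro-aldol cleavage at the quaternary C10 is avoided and no stereocentre is touched.

Step 4
Reactants: 7 vinyl ketone
Product: 8 epoxy vinyl ketone (both C4 epimers)
Conditions: mCPBA, CH2Cl2, 0 °C
Reagents that add atoms: 3-chloroperbenzoic acid, O=C(OO)c1cccc(Cl)c1
Why: Prilezhaev epoxidation is selective for the electron-rich 1,1-disubstituted isopropenyl alkene over the two electron-poor conjugated alkenes, and the new C4 centre is deliberately left as both epimers because step 5 erases it.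

Step 5
Reactants: 8 epoxy vinyl ketone
Product: 9 trans-fused decalin enedione with free C18 hydroxymethyl
Conditions: Cp2TiCl2, Mn dust, THF, rt (forms Cp2TiCl); added dropwise to 8 in THF (0.01 M), rt; aq. HCl
Reagents that add atoms: none
Why: Cp2TiCl transfers one electron to the oxirane, the more substituted C4–O bond breaks homolytically and both epoxide epimers give the same planar tertiary C4 radical with the titanium alkoxide on C18 (Nugent–RajanBabu reductive epoxide opening). The closest known reaction type is the titanocene-mediated epoxide opening with radical conjugate addition to enones, used here intramolecularly. Ring A closes by 6-endo-trig addition of the nucleophilic radical to the terminal C3 of the vinyl ketone, the beta carbon, which gives the stabilised alpha-keto radical, whereas 5-exo attack at C2 is polarity-mismatched and would give a primary radical; a second Cp2TiCl reduces the alpha-keto radical to a titanium enolate that is protonated on work-up. The new C4 stereocentre is set in a chair transition state anchored by the trans-diequatorial C5 and C10 substituents of ring B, in which the bulky CH2OTiCp2Cl group should take the equatorial site and CH3-19 the axial one beside CH3-20. The step needs 6-endo regiochemistry and one C4 configuration from two epimers; the enone polarity should secure the first and the carvone-derived C5 and C10 centres the second. Slow addition of the titanium reagent at high dilution should keep direct reduction of the vinyl ketone and intermolecular addition in check.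

Step 6
Reactants: 9 enedione
Product: 10 C1 ethylene dithioketal of 9
Conditions: HSCH2CH2SH, BF3·OEt2 (cat.), CH2Cl2, 0 °C
Reagents that add atoms: ethane-1,2-dithiol, SCCS
Why: Lewis acid-catalysed dithioketalisation should occur only at the saturated C1 ketone, because the C9 carbonyl is conjugated and flanked by the quaternary C10 and the methyl-bearing C8.

Step 7
Reactants: 10 dithioketal
Product: 11 decalin enone with C1 as CH2 (C9 ketone, C7=C8, C18-OH)
Conditions: Raney Ni (W-2, deactivated in refluxing acetone), EtOH, rt to 50 °C
Reagents that add atoms: none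
Why: Hydrogenolysis of both C–S bonds on nickel (Mozingo reduction) replaces the dithiolane by CH2 under neutral conditions that cannot trigger retro-Claisen cleavage, and deactivated nickel should spare the hindered trisubstituted enone.

Step 8
Reactants: 11 hydroxy enone
Product: 12 C18 TIPS ether of 11
Conditions: TIPSOTf, 2,6-lutidine, CH2Cl2, −78 to 0 °C
Reagents that add atoms: triisopropylsilyl triflate, CC(C)[Si](OS(=O)(=O)C(F)(F)F)(C(C)C)C(C)C
Why: Silylation of the neopentyl primary alcohol with the reactive silyl triflate gives an ether that withstands organolithium, chromate, dissolving-metal and hydride conditions and stays distinguishable from the primary TBS ether of the side chain.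

Step 9
Reactants: 13 (S)-citronellol
Product: 14 (S)-citronellol TBS ether
Conditions: TBSCl, imidazole, CH2Cl2, rt
Reagents that add atoms: tert-butyldimethylsilyl chloride, CC(C)(C)[Si](C)(C)Cl
Why: Imidazole-promoted silylation masks the future C15 hydroxyl as an ether stable to oxidative cleavage and to tert-butyllithium, leaving the C13 stereocentre untouched.

Step 10
Reactants: 14 citronellol TBS ether
Product: 15 (S)-6-[(tert-butyldimethylsilyl)oxy]-4-methylhexanoic acid
Conditions: RuCl3·xH2O (cat.), NaIO4, MeCN/EtOAc/H2O, 0 °C to rt
Reagents that add atoms: sodium periodate, [Na+].[O-]I(=O)(=O)=O; water, O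
Why: Ruthenium tetroxide generated catalytically from RuCl3 and NaIO4 cleaves the trisubstituted alkene to acetone and the carboxylic acid (Sharpless oxidative cleavage), far from the stereocentre.

Step 11
Reactants: 15 silyloxy acid
Product: 16 (R)-tert-butyl[(5-iodo-3-methylpentyl)oxy]dimethylsilane
Conditions: PhI(OAc)2, I2, cyclohexane/CH2Cl2, hν (tungsten lamp), 40 °C
Reagents that add atoms: iodine, II
Why: Photolysis of the acyl hypoiodite formed in situ releases CO2 and a primary radical that iodine traps (Suárez iododecarboxylation, a Hunsdiecker-type reaction), which shortens the chain by one carbon to the C11 iodide without touching C13.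

Step 12
Reactants: 16 side-chain iodide; 12 enone TIPS ether
Product: 18 C9 tertiary allylic alcohol carrying the C11–C16 chain (C7=C8, 15-OTBS, 18-OTIPS), via side-chain alkyllithium 17 (not isolated)
Conditions: 16, t-BuLi (2 equiv), Et2O/pentane, −78 °C; then 12, −78 to 0 °C; H2O
Reagents that add atoms: none
Why: Lithium–iodine exchange gives the primary alkyllithium, which adds 1,2 to the non-enolisable C9 ketone (organolithium carbonyl addition), probably anti to CH3-20, the configuration of the new carbinol being irrelevant because C9 becomes trigonal in step 13.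

Step 13
Reactants: 18 tertiary allylic alcohol
Product: 19 C7 ketone with C8=C9 double bond (15-OTBS, 18-OTIPS)
Conditions: pyridinium chlorochromate [C5H5NH][CrO3Cl], 4 Å molecular sieves, CH2Cl2, rt
Reagents that add atoms: pyridinium chlorochromate, [O-][Cr](=O)(=O)Cl.c1cc[nH+]cc1
Why: The tertiary allylic chromate ester undergoes a [3,3] shift to C7 and is oxidised there (Babler–Dauben oxidative transposition), which moves the oxygen from C9 to C7 and places the double bond between C8 and the chain-bearing C9.

Step 14
Reactants: 19 transposed enone
Product: 21 C7 enol triflate (C7=C8) with H-9 set, via lithium C7–C8 enolate 20 (not isolated)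
Conditions: Li, NH3(l)/THF, t-BuOH (1 equiv), −78 °C; isoprene; evaporate NH3; PhNTf2, THF, 0 °C to rt
Reagents that add atoms: N-phenylbis(trifluoromethanesulfonimide), O=S(=O)(N(c1ccccc1)S(=O)(=O)C(F)(F)F)C(F)(F)F
Why: Dissolving-metal reduction of the enone protonates the beta carbon C9 axially, which should give H-9 trans to CH3-20 with the side chain equatorial, and the regiodefined lithium enolate is then trapped on oxygen (McMurry–Scott enol triflate formation).

Step 15
Reactants: 21 enol triflate
Product: 22 C7=C8 alkene (15-OTBS, 18-OTIPS)
Conditions: Pd(OAc)2 (cat.), PPh3, HCO2H, Bu3N, DMF, 60 °C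
Reagents that add atoms: none
Why: Palladium-catalysed formate reduction of the enol triflate (Cacchi reduction) replaces OTf by H through oxidative addition, decarboxylation of the formate complex and reductive elimination, leaving the alkene in place and C9 untouched.

Step 16
Reactants: 22 alkene
Product: 23 7,8-epoxide with oxygen anti to CH3-20
Conditions: mCPBA, CH2Cl2, 0 °C
Reagents that add atoms: 3-chloroperbenzoic acid, O=C(OO)c1cccc(Cl)c1
Why: Prilezhaev epoxidation of the trisubstituted alkene should occur on the face opposite the axial CH3-20, which places the C8 oxygen anti to CH3-20 as the target requires.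

Step 17
Reactants: 23 epoxide
Product: 24 C8 tertiary alcohol (OH equatorial, CH3-17 axial; 15-OTBS, 18-OTIPS)
Conditions: LiEt3BH, THF, 0 °C to reflux; H2O
Reagents that add atoms: none
Why: The hindered hydride should open the epoxide by SN2 attack at the secondary C7 and not at the tertiary C8, whose backside is shielded by CH3-20 (regioselective reductive epoxide opening), so the C8–O bond and its configuration are retained.

Step 18
Reactants: 24 bis-silyl ether
Product: 25 C15 primary alcohol (8-OH free, 18-OTIPS)
Conditions: PPTS (cat.), EtOH, rt to 40 °C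
Reagents that add atoms: none
Why: Mild acid-catalysed solvolysis removes the unhindered primary TBS ether much faster than the neopentyl TIPS ether (selective desilylation) and does not ionise the tertiary C8 alcohol.

Step 19
Reactants: 25 diol; 26 2,2-dimethyl-1,3-dioxane-4,6-dione
Product: 27 C15 hydrogen malonate (18-OTIPS)
Conditions: 26, toluene, 80 °C
Reagents that add atoms: none
Why: The primary alcohol opens the dioxanedione thermally with loss of acetone and gives the malonic half ester directly (acylation by Meldrum's acid), the hindered tertiary C8 hydroxyl being unreactive at this temperature.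

Step 20
Reactants: 27 silylated half ester
Product: 28 target
Conditions: HF·pyridine, pyridine/THF, 0 °C to rt
Reagents that add atoms: none
Why: Fluoride cleaves the Si–O bond (desilylation) under mildly acidic conditions that should leave the malonate ester, the free acid and the tertiary alcohol intact.

**Compound list**

1 | (S)-carvone | CC1=CC[C@H](C(C)=C)CC1=O | starting material
2 | lithium enolate of 1 (enolate between the carbonyl carbon and the alpha-prime carbon) | CC1=CC[C@H](C(C)=C)C=C1[O-].[Li+] | intermediate (not isolated)
3 | (5S,6RS)-2,6-dimethyl-5-(prop-1-en-2-yl)cyclohex-2-en-1-one (6-methylcarvone) | CC1=CC[C@H](C(C)=C)C(C)C1=O | intermediate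
4 | acrolein | C=CC=O | starting material
5 | lithium enolate of 3 (tetrasubstituted) | CC1=CC[C@H](C(C)=C)C(C)=C1[O-].[Li+] | intermediate (not isolated)
6 | (5R,6S)-6-(1-hydroxyprop-2-en-1-yl)-2,6-dimethyl-5-(prop-1-en-2-yl)cyclohex-2-en-1-one, carbinol epimers | O=C1[C@](C)(C(O)C=C)[C@@H](C(C)=C)CC=C1C | intermediate
7 | (5R,6S)-6-acryloyl-2,6-dimethyl-5-(prop-1-en-2-yl)cyclohex-2-en-1-one | O=C1[C@](C)(C(=O)C=C)[C@@H](C(C)=C)CC=C1C | intermediate
8 | (5S,6S)-6-acryloyl-2,6-dimethyl-5-(2-methyloxiran-2-yl)cyclohex-2-en-1-one, both oxirane epimers | O=C1[C@](C)(C(=O)C=C)[C@@H](C2(C)CO2)CC=C1C | intermediate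
9 | (4aR,5S,8aS)-5-(hydroxymethyl)-2,5,8a-trimethyl-4a,5,6,7-tetrahydronaphthalene-1,8(4H,8aH)-dione (C1 and C9 ketones, C7=C8, trans fusion, CH3-19 cis to CH3-20) | O=C1[C@]2(C)C(=O)CC[C@](C)(CO)[C@H]2CC=C1C | intermediate
10 | C1 spiro-1,3-dithiolane of 9 | O=C1[C@]2(C)C3(SCCS3)CC[C@](C)(CO)[C@H]2CC=C1C | intermediate
11 | (4aR,5S,8aR)-5-(hydroxymethyl)-2,5,8a-trimethyl-4a,5,6,7,8,8a-hexahydronaphthalen-1(4H)-one | O=C1[C@]2(C)CCC[C@](C)(CO)[C@H]2CC=C1C | intermediate
12 | C18 triisopropylsilyl ether of 11 | O=C1[C@]2(C)CCC[C@](C)(CO[Si](C(C)C)(C(C)C)C(C)C)[C@H]2CC=C1C | intermediate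
13 | (S)-citronellol | C[C@H](CCO)CCC=C(C)C | starting material
14 | (S)-citronellol tert-butyldimethylsilyl ether | C[C@H](CCO[Si](C)(C)C(C)(C)C)CCC=C(C)C | intermediate
15 | (S)-6-[(tert-butyldimethylsilyl)oxy]-4-methylhexanoic acid | C[C@H](CCO[Si](C)(C)C(C)(C)C)CCC(=O)O | intermediate
16 | (R)-tert-butyl[(5-iodo-3-methylpentyl)oxy]dimethylsilane | C[C@H](CCO[Si](C)(C)C(C)(C)C)CCI | intermediate
17 | alkyllithium from 16 (Li in place of I) | C[C@H](CCO[Si](C)(C)C(C)(C)C)CC[Li] | intermediate (not isolated)
18 | 15-OTBS, 18-OTIPS labd-7-en-9-ol of the ent series (C9 configuration undefined; C4, C5, C10, C13 as in target) | C[C@H](CCO[Si](C)(C)C(C)(C)C)CCC1(O)[C@]2(C)CCC[C@](C)(CO[Si](C(C)C)(C(C)C)C(C)C)[C@H]2CC=C1C | intermediate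
19 | 15-OTBS, 18-OTIPS ent-labd-8-en-7-one | C[C@H](CCO[Si](C)(C)C(C)(C)C)CCC=1[C@]2(C)CCC[C@](C)(CO[Si](C(C)C)(C(C)C)C(C)C)[C@H]2CC(=O)C=1C | intermediate
20 | lithium C7–C8 enolate of the 9-H ketone (H-9 trans to CH3-20) | C[C@H](CCO[Si](C)(C)C(C)(C)C)CC[C@H]1[C@]2(C)CCC[C@](C)(CO[Si](C(C)C)(C(C)C)C(C)C)[C@H]2CC([O-])=C1C.[Li+] | intermediate (not isolated)
21 | 15-OTBS, 18-OTIPS ent-labd-7-en-7-yl triflate | C[C@H](CCO[Si](C)(C)C(C)(C)C)CC[C@H]1[C@]2(C)CCC[C@](C)(CO[Si](C(C)C)(C(C)C)C(C)C)[C@H]2CC(OS(=O)(=O)C(F)(F)F)=C1C | intermediate
22 | 15-OTBS, 18-OTIPS ent-labd-7-ene | C[C@H](CCO[Si](C)(C)C(C)(C)C)CC[C@H]1[C@]2(C)CCC[C@](C)(CO[Si](C(C)C)(C(C)C)C(C)C)[C@H]2CC=C1C | intermediate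
23 | 7,8-epoxide of 22, oxygen anti to CH3-20 | C[C@H](CCO[Si](C)(C)C(C)(C)C)CC[C@H]1[C@]2(C)CCC[C@](C)(CO[Si](C(C)C)(C(C)C)C(C)C)[C@H]2C[C@@H]3O[C@@]31C | intermediate
24 | 15-OTBS, 18-OTIPS ent-labdan-8-ol (8-OH equatorial, anti to CH3-20) | C[C@H](CCO[Si](C)(C)C(C)(C)C)CC[C@H]1[C@]2(C)CCC[C@](C)(CO[Si](C(C)C)(C(C)C)C(C)C)[C@H]2CC[C@]1(C)O | intermediate
25 | 18-OTIPS ent-labdane-8,15-diol | C[C@H](CCO)CC[C@H]1[C@]2(C)CCC[C@](C)(CO[Si](C(C)C)(C(C)C)C(C)C)[C@H]2CC[C@]1(C)O | intermediate
26 | 2,2-dimethyl-1,3-dioxane-4,6-dione (Meldrum's acid) | CC1(C)OC(=O)CC(=O)O1 | starting material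
27 | 18-OTIPS ent-labdane-8,15-diol 15-(hydrogen malonate) | C[C@H](CCOC(=O)CC(=O)O)CC[C@H]1[C@]2(C)CCC[C@](C)(CO[Si](C(C)C)(C(C)C)C(C)C)[C@H]2CC[C@]1(C)O | intermediate
28 | 3-{[(4S,5S,8S,9S,10R,13S)-8,18-dihydroxylabdan-15-yl]oxy}-3-oxopropanoic acid (CNP0324566.1) | C[C@H](CCOC(=O)CC(=O)O)CC[C@H]1[C@]2(C)CCC[C@](C)(CO)[C@H]2CC[C@]1(C)O | target

**Step count**

Total step count: 20. Longest linear sequence: 17 (steps 1–8 and 12–20, from 1 to 28); the side chain takes 3 steps (9–11).

**Steps most likely to fail**

1. Step 5. What may go wrong:
- electron transfer from trivalent titanium to the vinyl ketone before the epoxide is opened;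
- loss of a hydrogen atom from the C4 radical to give an allylic alcohol instead of ring closure;
- insufficient discrimination between the two faces of the planar C4 radical.

Fallback (polar instead of radical formation of the same C3–C4 bond): setting out from 8, a Lewis acid-induced Meinwald rearrangement (BF3·OEt2, CH2Cl2, −78 °C) should shift a hydride from C18 to C4 and give 2-(2-acryloyl-2,4-dimethyl-3-oxocyclohex-4-en-1-yl)propanal F1. Condensation of F1 with pyrrolidine (cat. AcOH, toluene, rt) gives the C4=C18 enamine, which should add 6-endo to the vinyl ketone (Stork enamine Michael addition). Hydrolysis with aqueous AcOH should then give the C18 aldehyde analogue of 9 F2, with the bulkier enamine carbon expected equatorial for the same steric reason as in step 5. Chemoselective reduction of the aldehyde (NaBH4, MeOH/CH2Cl2, −78 °C) comes back to the route at 9.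

2. Step 7. What may go wrong: hydrogen adsorbed on the nickel saturates the C7=C8 bond of the enone or reduces the C9 carbonyl while the C–S bonds are cleaved.

Fallback (hydrazone reduction instead of desulfurisation): setting out from 9 and bypassing 10, TsNHNH2 (EtOH, 50 °C) should condense only with the unconjugated, less hindered C1 ketone to give the C1 tosylhydrazone of 9 F3. Catecholborane (CHCl3, 0 °C) followed by NaOAc·3H2O at reflux should convert F3 to the methylene compound with loss of sulfinate and nitrogen (Kabalka variant of the Caglioti reduction), since the ring-locked s-trans enone is inert to this borane. The route is rejoined at 11.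

3. Step 17. What may go wrong: the hydride must open the epoxide against the trans-diaxial preference of the rigid decalin, so the reaction may stall and base-induced isomerisation to an allylic alcohol may take over.

Fallback (radical hydration instead of epoxide opening): setting out from 22, Mukaiyama hydration (Mn(dpm)3 cat., PhSiH3, O2, i-PrOH, 0 °C to rt) should generate the tertiary C8 radical by hydrogen-atom transfer. Oxygen should trap it anti to CH3-20 as the C8 hydroperoxide corresponding to 24 F4, which PPh3 reduces in the same flask, so that the route is rejoined at 24.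

**Further compounds**

F1 | step 5 | 2-(2-acryloyl-2,4-dimethyl-3-oxocyclohex-4-en-1-yl)propanal, ring configuration as in 8, both C4 epimers | O=C1[C@](C)(C(=O)C=C)[C@@H](C(C)C=O)CC=C1C
F2 | step 5 | C18 aldehyde analogue of 9 (CHO in place of CH2OH) | O=C1[C@]2(C)C(=O)CC[C@](C)(C=O)[C@H]2CC=C1C
F3 | step 7 | C1 tosylhydrazone of 9 | O=C1[C@]2(C)C(=NNS(=O)(=O)c3ccc(C)cc3)CC[C@](C)(CO)[C@H]2CC=C1C
F4 | step 17 | C8 hydroperoxide corresponding to 24 | C[C@H](CCO[Si](C)(C)C(C)(C)C)CC[C@H]1[C@]2(C)CCC[C@](C)(CO[Si](C(C)C)(C(C)C)C(C)C)[C@H]2CC[C@]1(C)OO
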